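## Retrosynthetic overview

1. The target comes from radical removal of a temporary hydroxyl on the CH2 that links chroman C2 to the enone; that hydroxyl exists only to steer the key step. The cyclohexenone ring is made last, by nickel-catalysed insertion of an internal alkyne into the C(=O)–CH2 bond of a cis-fused cyclobutanone: the bond from the carbonyl carbon (C4) to the alkyne-derived α-carbon (C5) forms first, and C6–C7 completes the ring.
2. Enabling feature: in the hexahydroindenone the C4 ketone lies between the quaternary fusion carbon C3a and the tetrasubstituted C5=C6 alkene, and C7H2 ties C6 to the second quaternary fusion carbon C7a. C4–C3a–C7a–C7 is thus a disguised cyclobutanone fused to the cyclopentane ring, and C5=C6 a disguised alkyne.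
3. The alkyne comes from (R)-chroman-2-carbaldehyde and 2-methylpent-4-yn-2-ol by acetylide addition; the chroman comes from an enantioselective Wacker cyclization of an ortho-alkenylphenol.
4. The cyclobutanone comes from dichloroketene [2+2] cycloaddition to 1,2-dimethylcyclopentene (cis vicinal quaternary carbons), dechlorination, and resolution as a chiral ketal.
5. Ring order: cyclopentane (bought), then cyclobutane; separately the dihydropyran ring of the chroman; cyclohexenone last, with the cyclobutane consumed.

Key step: step 12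

Assumption: in step 8 the (R,R) ligand is taken to give the (R)-chroman by analogy with related alkenylphenols (the antipodal ligand is used if the sense is opposite); the carbinol center made in step 10 is temporary and is carried as an epimer mixture until step 15 removes it.

## Route

Step 1
Reactants: 1 1,2-dimethylcyclopentene
Product: 2 rac-(1R,5S)-7,7-dichloro-1,5-dimethylbicyclo[3.2.0]heptan-6-one
Conditions: Cl3CCOCl, Zn–Cu couple, POCl3, Et2O, reflux
Reagents that add atoms: trichloroacetyl chloride, ClC(=O)C(Cl)(Cl)Cl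
Why: Ketene–alkene [2+2] cycloaddition: dichloroketene made in situ by zinc dechlorination adds suprafacially to the tetrasubstituted alkene, so the two methyl-bearing quaternary carbons are set cis (racemic) in one step.

Step 2
Reactants: 2 rac-(1R,5S)-7,7-dichloro-1,5-dimethylbicyclo[3.2.0]heptan-6-one
Product: 3 rac-(1S,5S)-1,5-dimethylbicyclo[3.2.0]heptan-6-one
Conditions: Zn, AcOH, 70 °C
Reagents that add atoms: none
Why: Reductive dechlorination of an α,α-dichloroketone by zinc in acetic acid proceeds through the zinc enolate and touches neither the four-membered ring nor the quaternary centers.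

Step 3
Reactants: 3 rac-(1S,5S)-1,5-dimethylbicyclo[3.2.0]heptan-6-one
Product: 4 (1S,4'R,5S,5'R)-1,5-dimethyl-4',5'-diphenylspiro[bicyclo[3.2.0]heptane-6,2'-[1,3]dioxolane]
Conditions: (R,R)-hydrobenzoin, p-TsOH (cat.), benzene, reflux (Dean–Stark); diastereomers separated on silica and by crystallization
Reagents that add atoms: (1R,2R)-1,2-diphenylethane-1,2-diol, O[C@H](c1ccccc1)[C@H](O)c1ccccc1
Why: Resolution of a racemic ketone as diastereomeric ketals of a C2-symmetric diol: the spiro carbon is not stereogenic, so only two diastereomers form, they differ in the sense of the bicycle and are separated, and the (1S,5S) series is assigned by crystallography.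

Step 4
Reactants: 4 (1S,4'R,5S,5'R)-1,5-dimethyl-4',5'-diphenylspiro[bicyclo[3.2.0]heptane-6,2'-[1,3]dioxolane]
Product: 5 (1S,5S)-1,5-dimethylbicyclo[3.2.0]heptan-6-one
Conditions: CF3CO2H/H2O (9:1), CH2Cl2, 0 °C to rt
Reagents that add atoms: water, O
Why: Acid-catalysed ketal hydrolysis returns the ketone as a single enantiomer, since its stereocenters are quaternary and cannot epimerize, and the diol is recovered.

Step 5
Reactants: 6 4-methoxy-2-methylphenol
Product: 7 2-iodo-4-methoxy-6-methylphenol
Conditions: N-iodosuccinimide, p-TsOH (cat.), MeCN, 0 °C to rt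
Reagents that add atoms: N-iodosuccinimide, O=C1CCC(=O)N1I
Why: Electrophilic aromatic iodination is directed by the free hydroxyl to its only open ortho position, the para position being occupied by methoxy.

Step 6
Reactants: 7 2-iodo-4-methoxy-6-methylphenol; 8 but-3-en-2-ol
Product: 10 4-(2-hydroxy-5-methoxy-3-methylphenyl)butan-2-one, via enol 9 (not isolated)
Conditions: Pd(OAc)2 (5 mol%), Bu4NCl, NaHCO3, DMF, 60 °C
Reagents that add atoms: none
Why: Heck reaction of an aryl iodide with an allylic alcohol: carbopalladation at the terminal alkene carbon and β-hydride elimination toward the carbinol carbon give the enol, which tautomerizes to the methyl ketone.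

Step 7
Reactants: 10 4-(2-hydroxy-5-methoxy-3-methylphenyl)butan-2-one
Product: 11 4-methoxy-2-methyl-6-(3-methylpent-3-en-1-yl)phenol (E/Z mixture)
Conditions: EtPPh3Br (3.5 equiv), KOt-Bu (3.4 equiv), THF, 0 °C to reflux
Reagents that add atoms: ethyltriphenylphosphonium bromide, CC[P+](c1ccccc1)(c1ccccc1)c1ccccc1.[Br-]
Why: Wittig olefination with a non-stabilized ylide (in excess, since the phenol takes up one equivalent of base) gives the trisubstituted alkene, whose E/Z mixture is used directly.

Step 8
Reactants: 11 4-methoxy-2-methyl-6-(3-methylpent-3-en-1-yl)phenol (E/Z mixture)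
Product: 12 (2R)-2-ethenyl-6-methoxy-2,8-dimethyl-3,4-dihydro-2H-chromene
Conditions: Pd(OCOCF3)2 (10 mol%), (R,R)-Bn-BOXAX [2,2'-bis((4R)-4-benzyl-4,5-dihydrooxazol-2-yl)-1,1'-binaphthyl] (20 mol%), p-benzoquinone (4 equiv), MeOH, rt
Reagents that add atoms: none
Why: Enantioselective Wacker-type oxidative cyclization: the chiral bis(oxazoline) complex of divalent palladium selects one alkene face for 6-exo oxypalladation by the phenol, which sets the quaternary C2 center as R, β-hydride elimination from the methyl group releases the vinyl group, and benzoquinone reoxidizes the metal.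

Step 9
Reactants: 12 (2R)-2-ethenyl-6-methoxy-2,8-dimethyl-3,4-dihydro-2H-chromene
Product: 14 (2R)-6-methoxy-2,8-dimethyl-3,4-dihydro-2H-chromene-2-carbaldehyde, via diol 13 (not isolated)
Conditions: OsO4 (2 mol%), NaIO4 (4 equiv), 2,6-lutidine, 1,4-dioxane/H2O (3:1), rt
Reagents that add atoms: sodium periodate, [Na+].[O-]I(=O)(=O)=O
Why: Lemieux–Johnson oxidation (osmium-catalysed dihydroxylation, then periodate cleavage of the diol) shortens the vinyl group to the aldehyde without attacking the electron-rich arene, and the quaternary α-carbon cannot epimerize.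

Step 10
Reactants: 14 (2R)-6-methoxy-2,8-dimethyl-3,4-dihydro-2H-chromene-2-carbaldehyde; 15 2-methylpent-4-yn-2-ol
Product: 17 1-[(2R)-6-methoxy-2,8-dimethyl-3,4-dihydro-2H-chromen-2-yl]-5-methylhex-2-yne-1,5-diol (both C1 epimers), via dilithium alkynolate 16 (not isolated)
Conditions: 15 (1.5 equiv), n-BuLi (3.0 equiv), THF, −78 to 0 °C; then 14, −78 to 0 °C; H2O
Reagents that add atoms: none
Why: 1,2-Addition of a lithium acetylide (as the alkoxide–acetylide dianion) to a non-enolizable aldehyde; the new carbinol center is temporary, so its configuration is not controlled.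

Step 11
Reactants: 17 1-[(2R)-6-methoxy-2,8-dimethyl-3,4-dihydro-2H-chromen-2-yl]-5-methylhex-2-yne-1,5-diol
Product: 18 (2R)-6-methoxy-2,8-dimethyl-2-{5-methyl-1,5-bis[(triethylsilyl)oxy]hex-2-yn-1-yl}-3,4-dihydro-2H-chromene
Conditions: Et3SiOTf (3 equiv), 2,6-lutidine, CH2Cl2, −78 to 0 °C
Reagents that add atoms: triethylsilyl trifluoromethanesulfonate, CC[Si](CC)(CC)OS(=O)(=O)C(F)(F)F
Why: Silylation with a silyl triflate and a hindered base covers both the secondary propargylic and the tertiary hydroxyl, which shields them from zerovalent nickel and makes the propargylic substituent large.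

Step 12
Reactants: 5 (1S,5S)-1,5-dimethylbicyclo[3.2.0]heptan-6-one; 18 (2R)-6-methoxy-2,8-dimethyl-2-{5-methyl-1,5-bis[(triethylsilyl)oxy]hex-2-yn-1-yl}-3,4-dihydro-2H-chromene
Product: 21 (3aS,7aS)-6-{[(2R)-6-methoxy-2,8-dimethyl-3,4-dihydro-2H-chromen-2-yl][(triethylsilyl)oxy]methyl}-3a,7a-dimethyl-5-{2-methyl-2-[(triethylsilyl)oxy]propyl}-1,2,3,3a,7,7a-hexahydro-4H-inden-4-one, via oxanickelacyclopentene 19 (not isolated), via nickelacycloheptenone 20 (not isolated)
Conditions: Ni(cod)2 (10 mol%), PCy3 (20 mol%), toluene, 100 °C; 5 (2 equiv)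
Reagents that add atoms: none
Why: Zerovalent nickel couples the ketone carbonyl of 5 and the alkyne of 18 by oxidative cyclization to the spiro oxanickelacyclopentene 19, in which the new bond joins the carbonyl carbon (C4 of the product) to the alkyne carbon that carries the CH2C(Me)2OSiEt3 arm (C5); β-carbon elimination then opens the strained cyclobutane to the seven-membered nickelacycle 20, and reductive elimination joins C7 to C6. The closest known reaction type is the nickel-catalysed intermolecular insertion of internal alkynes into cyclobutanones, a formal [4+2] ring expansion to 2,3-disubstituted cyclohexenones. The cyclohexenone ring is closed as a two-bond annulation, C4–C5 in the oxidative cyclization and C6–C7 in the reductive elimination, with the four-membered ring consumed. No stereocenter is formed: the two quaternary carbons of 5 lie outside the bonds made and broken, so the cis fusion and the 3aS,7aS configuration are carried over unchanged. Two selectivities are needed: the alkyne must place its silyloxymethine-bearing carbon on nickel and its unbranched end on the hindered carbonyl, which the α-branched, inductively withdrawing propargylic substituent secures by steric and electronic bias; and β-carbon elimination must break the C6–C7 (CH2) bond of 5 and not the bond to the quaternary carbon, which the shift of a primary alkyl to nickel favors, the resulting neopentyl-type alkylnickel having no β-hydrogen.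

Step 13
Reactants: 21 (3aS,7aS)-6-{[(2R)-6-methoxy-2,8-dimethyl-3,4-dihydro-2H-chromen-2-yl][(triethylsilyl)oxy]methyl}-3a,7a-dimethyl-5-{2-methyl-2-[(triethylsilyl)oxy]propyl}-1,2,3,3a,7,7a-hexahydro-4H-inden-4-one
Product: 22 (3aS,7aS)-6-{hydroxy[(2R)-6-methoxy-2,8-dimethyl-3,4-dihydro-2H-chromen-2-yl]methyl}-5-(2-hydroxy-2-methylpropyl)-3a,7a-dimethyl-1,2,3,3a,7,7a-hexahydro-4H-inden-4-one
Conditions: HF·pyridine, pyridine, THF, 0 °C to rt
Reagents that add atoms: none
Why: Fluoride cleavage of both silyl ethers with pyridine-buffered HF avoids basic conditions, under which deprotonation at the carbon next to the chroman could expel the aryloxy group.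

Step 14
Reactants: 22 (3aS,7aS)-6-{hydroxy[(2R)-6-methoxy-2,8-dimethyl-3,4-dihydro-2H-chromen-2-yl]methyl}-5-(2-hydroxy-2-methylpropyl)-3a,7a-dimethyl-1,2,3,3a,7,7a-hexahydro-4H-inden-4-one
Product: 23 O-phenyl thiocarbonate of the secondary alcohol of 22 (carbinol oxygen carries C(=S)OPh)
Conditions: PhOC(S)Cl, pyridine, DMAP (cat.), CH2Cl2, 0 °C to rt
Reagents that add atoms: O-phenyl chlorothionoformate, S=C(Cl)Oc1ccccc1
Why: Thioacylation of the secondary alcohol with an aryl chlorothionoformate (first half of a Barton–McCombie deoxygenation) is chemoselective because the tertiary alcohol is too hindered to react.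

Step 15
Reactants: 23 O-phenyl thiocarbonate of the secondary alcohol of 22
Product: 24 (3aS,7aS)-5-(2-hydroxy-2-methylpropyl)-6-{[(2R)-6-methoxy-2,8-dimethyl-3,4-dihydro-2H-chromen-2-yl]methyl}-3a,7a-dimethyl-1,2,3,3a,7,7a-hexahydro-4H-inden-4-one
Conditions: Bu3SnH, AIBN (cat.), toluene, 90 °C
Reagents that add atoms: none
Why: Barton–McCombie deoxygenation: the stannyl radical adds to the thiocarbonyl, β-scission gives a radical delocalized over the enone, and hydrogen transfer at its less hindered exocyclic terminus returns the conjugated tetrasubstituted enone under neutral conditions, which removes the temporary stereocenter and leaves the three permanent ones untouched.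

## Compound list

1 | 1,2-dimethylcyclopentene | CC1=C(C)CCC1 | starting material
2 | rac-(1R,5S)-7,7-dichloro-1,5-dimethylbicyclo[3.2.0]heptan-6-one (cis-fused racemate, one enantiomer drawn) | O=C1[C@@]2(C)CCC[C@@]2(C)C1(Cl)Cl | intermediate
3 | rac-(1S,5S)-1,5-dimethylbicyclo[3.2.0]heptan-6-one (cis-fused racemate, one enantiomer drawn) | O=C1[C@@]2(C)CCC[C@@]2(C)C1 | intermediate
4 | (1S,4'R,5S,5'R)-1,5-dimethyl-4',5'-diphenylspiro[bicyclo[3.2.0]heptane-6,2'-[1,3]dioxolane] | C13(O[C@H](c4ccccc4)[C@@H](c4ccccc4)O3)[C@@]2(C)CCC[C@@]2(C)C1 | intermediate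
5 | (1S,5S)-1,5-dimethylbicyclo[3.2.0]heptan-6-one (single enantiomer) | O=C1[C@@]2(C)CCC[C@@]2(C)C1 | intermediate
6 | 4-methoxy-2-methylphenol | COc1ccc(O)c(C)c1 | starting material
7 | 2-iodo-4-methoxy-6-methylphenol | COc1cc(C)c(O)c(I)c1 | intermediate
8 | but-3-en-2-ol (racemic) | CC(O)C=C | starting material
9 | 4-(2-hydroxy-5-methoxy-3-methylphenyl)but-2-en-2-ol (enol) | COc1cc(C)c(O)c(CC=C(C)O)c1 | intermediate (not isolated)
10 | 4-(2-hydroxy-5-methoxy-3-methylphenyl)butan-2-one | COc1cc(C)c(O)c(CCC(C)=O)c1 | intermediate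
11 | 4-methoxy-2-methyl-6-(3-methylpent-3-en-1-yl)phenol (E/Z mixture) | COc1cc(C)c(O)c(CCC(C)=CC)c1 | intermediate
12 | (2R)-2-ethenyl-6-methoxy-2,8-dimethyl-3,4-dihydro-2H-chromene | COc1cc(C)c2c(c1)CC[C@](C)(C=C)O2 | intermediate
13 | 1-[(2R)-6-methoxy-2,8-dimethyl-3,4-dihydro-2H-chromen-2-yl]ethane-1,2-diol (both C1 epimers) | COc1cc(C)c2c(c1)CC[C@](C)(C(O)CO)O2 | intermediate (not isolated)
14 | (2R)-6-methoxy-2,8-dimethyl-3,4-dihydro-2H-chromene-2-carbaldehyde | COc1cc(C)c2c(c1)CC[C@](C)(C=O)O2 | intermediate
15 | 2-methylpent-4-yn-2-ol | CC(C)(O)CC#C | starting material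
16 | dilithium salt of 15 (lithium alkoxide and lithium acetylide) | [Li+].[Li+].CC(C)([O-])CC#[C-] | intermediate (not isolated)
17 | 1-[(2R)-6-methoxy-2,8-dimethyl-3,4-dihydro-2H-chromen-2-yl]-5-methylhex-2-yne-1,5-diol (both C1 epimers) | COc1cc(C)c2c(c1)CC[C@](C)(C(O)C#CCC(C)(C)O)O2 | intermediate
18 | (2R)-6-methoxy-2,8-dimethyl-2-{5-methyl-1,5-bis[(triethylsilyl)oxy]hex-2-yn-1-yl}-3,4-dihydro-2H-chromene (both C1 epimers) | COc1cc(C)c2c(c1)CC[C@](C)(C(O[Si](CC)(CC)CC)C#CCC(C)(C)O[Si](CC)(CC)CC)O2 | intermediate
19 | spiro oxanickelacyclopentene (PCy3 on nickel): Ni bound to the carbinol oxygen of the former ketone carbon and to the alkyne carbon bearing the silyloxymethine group; cyclobutane intact | COc1cc(C)c2c(c1)CC[C@](C)(C(O[Si](CC)(CC)CC)C1=C(CC(C)(C)O[Si](CC)(CC)CC)C3(O[Ni]1P(C1CCCCC1)(C1CCCCC1)C1CCCCC1)[C@@]4(C)CCC[C@@]4(C)C3)O2 | intermediate (not isolated)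
20 | nickelacycloheptenone (PCy3 on nickel): Ni bound to the alkenyl carbon (future C6) and to the ring-opened CH2 (future C7); ketone restored | COc1cc(C)c2c(c1)CC[C@](C)(C(O[Si](CC)(CC)CC)C1=C(CC(C)(C)O[Si](CC)(CC)CC)C(=O)[C@@]3(C)CCC[C@@]3(C)C[Ni]1P(C1CCCCC1)(C1CCCCC1)C1CCCCC1)O2 | intermediate (not isolated)
21 | (3aS,7aS)-6-{[(2R)-6-methoxy-2,8-dimethyl-3,4-dihydro-2H-chromen-2-yl][(triethylsilyl)oxy]methyl}-3a,7a-dimethyl-5-{2-methyl-2-[(triethylsilyl)oxy]propyl}-1,2,3,3a,7,7a-hexahydro-4H-inden-4-one (both carbinol epimers) | COc1cc(C)c2c(c1)CC[C@](C)(C(O[Si](CC)(CC)CC)C1=C(CC(C)(C)O[Si](CC)(CC)CC)C(=O)[C@@]3(C)CCC[C@@]3(C)C1)O2 | intermediate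
22 | (3aS,7aS)-6-{hydroxy[(2R)-6-methoxy-2,8-dimethyl-3,4-dihydro-2H-chromen-2-yl]methyl}-5-(2-hydroxy-2-methylpropyl)-3a,7a-dimethyl-1,2,3,3a,7,7a-hexahydro-4H-inden-4-one (both carbinol epimers) | COc1cc(C)c2c(c1)CC[C@](C)(C(O)C1=C(CC(C)(C)O)C(=O)[C@@]3(C)CCC[C@@]3(C)C1)O2 | intermediate
23 | O-phenyl thiocarbonate of the secondary alcohol of 22 (both carbinol epimers) | COc1cc(C)c2c(c1)CC[C@](C)(C(OC(=S)Oc1ccccc1)C1=C(CC(C)(C)O)C(=O)[C@@]3(C)CCC[C@@]3(C)C1)O2 | intermediate
24 | (3aS,7aS)-5-(2-hydroxy-2-methylpropyl)-6-{[(2R)-6-methoxy-2,8-dimethyl-3,4-dihydro-2H-chromen-2-yl]methyl}-3a,7a-dimethyl-1,2,3,3a,7,7a-hexahydro-4H-inden-4-one | COc1cc(C)c2c(c1)CC[C@](C)(CC1=C(CC(C)(C)O)C(=O)[C@@]3(C)CCC[C@@]3(C)C1)O2 | target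

## Step count and risks

Total step count: 15. Longest linear sequence: 11 steps (steps 5 to 15, from 4-methoxy-2-methylphenol); the cyclobutanone branch (steps 1 to 4) joins at step 12.

Steps most likely to fail:

1. Step 12. The oxidative cyclization may be too slow because the ketone is flanked by a quaternary carbon and the alkyne is α-branched, so that alkyne oligomerization or β-elimination of the silyloxy group from the alkenylnickel takes over; partial loss of regiocontrol in the alkyne insertion is the second hazard. Fallback, setting out from 5 (with 14 as partner) and returning to the route at 22: the lithium enolate of 5 (LiN(i-Pr)2, THF, −78 °C) is C-acylated at C7 by 5,5-dimethyldihydrofuran-2(3H)-one to give (1S,5S)-7-(4-hydroxy-4-methylpentanoyl)-1,5-dimethylbicyclo[3.2.0]heptan-6-one F1. NaOMe in MeOH at reflux opens the strained β-diketone by retro-Claisen attack at the ring carbonyl and recloses the keto ester by Dieckmann condensation, giving (3aS,7aS)-5-(2-hydroxy-2-methylpropyl)-3a,7a-dimethylhexahydro-1H-indene-4,6(5H)-dione F2. KN(SiMe3)2 and PhNTf2 (THF, −78 °C) sulfonylate the enolate oxygen remote from the quaternary carbon to give (3aS,7aS)-5-(2-hydroxy-2-methylpropyl)-3a,7a-dimethyl-4-oxo-2,3,3a,4,7,7a-hexahydro-1H-inden-6-yl trifluoromethanesulfonate F3. Nozaki–Hiyama–Kishi coupling of F3 with aldehyde 14 (CrCl2, NiCl2 cat., DMF, rt) gives diol 22.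

2. Step 15. Hydrogen transfer may go to the ring terminus of the delocalized radical (deconjugated product), the radical may fragment with loss of the chroman aryloxy group, or the allylic thionocarbonate may undergo a thermal [3,3] shift before it is reduced. Fallback, setting out from 22 and returning at 24: acetylation (Ac2O, pyridine, DMAP cat., CH2Cl2) gives the acetate of the secondary alcohol of 22 F4, which is reduced by two-electron transfer with SmI2 in THF/MeOH at −78 °C; acetate is expelled from the γ-position and the samarium dienolate is protonated at once at low temperature, so that it cannot expel the chroman oxygen, giving 24.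

3. Step 3. The two diastereomeric ketals may co-elute and co-crystallize, so that no resolution is achieved. Fallback, setting out from 3 and returning at 5: enzymatic kinetic resolution with a Baeyer–Villiger monooxygenase of the cyclohexanone monooxygenase class (air, NADPH recycled by glucose and glucose dehydrogenase, buffer pH 8, 25 °C). A variant is selected by screening that oxidizes the (1R,5R)-enantiomer to (3aR,6aR)-3a,6a-dimethylhexahydro-2H-cyclopenta[b]furan-2-one F5, and the unreacted (1S,5S)-ketone 5 is isolated.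

Further compounds
F1 | step 12 | (1S,5S)-7-(4-hydroxy-4-methylpentanoyl)-1,5-dimethylbicyclo[3.2.0]heptan-6-one | O=C1[C@@]2(C)CCC[C@@]2(C)C1C(=O)CCC(C)(C)O
F2 | step 12 | (3aS,7aS)-5-(2-hydroxy-2-methylpropyl)-3a,7a-dimethylhexahydro-1H-indene-4,6(5H)-dione | O=C1C(CC(C)(C)O)C(=O)[C@@]2(C)CCC[C@@]2(C)C1
F3 | step 12 | (3aS,7aS)-5-(2-hydroxy-2-methylpropyl)-3a,7a-dimethyl-4-oxo-2,3,3a,4,7,7a-hexahydro-1H-inden-6-yl trifluoromethanesulfonate | FC(F)(F)S(=O)(=O)OC1=C(CC(C)(C)O)C(=O)[C@@]2(C)CCC[C@@]2(C)C1
F4 | step 15 | acetate of the secondary alcohol of 22 | COc1cc(C)c2c(c1)CC[C@](C)(C(OC(C)=O)C1=C(CC(C)(C)O)C(=O)[C@@]3(C)CCC[C@@]3(C)C1)O2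
F5 | step 3 | (3aR,6aR)-3a,6a-dimethylhexahydro-2H-cyclopenta[b]furan-2-one | O=C1O[C@]2(C)CCC[C@]2(C)C1
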